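The data are calculated for substances that don't exist; noise was put on by code.

Violet lost a smaller share of its D than teal and ochre did.

| flask | D | Q | Z | remark | time |
|---|---|---|---|---|---|
| teal | 0.40 M (fed, over 80 min) | 0.056 M | 2 mM | run made earlier |  |
| ochre | 0.40 M (fed, over 80 min) | 0.088 M | 2 mM | run made earlier |  |
| violet | 0.20 M (fed, over 80 min) | 0.040 M | 2 mM | run made earlier |  |
| flask | 0.40 M (fed, over 80 min) | 0.0400 M | 2.0 mM |  | 6.0 d |

| run | time / d | D / % | L / % | E / % | G / % |
|---|---|---|---|---|---|
| teal | 0.625 | 0 | 55.4 | 14.5 | 1.5 |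
| teal | 1.25 | 0 | 56.9 | 14.5 | 0.1 |
| teal | 1.67 | 0.9 | 57.6 | 14.0 | 0.2 |
| teal | 2.50 | 0 | 56.9 | 14.8 | 0 |
| teal | 3.00 | 0 | 57.9 | 14.5 | 0 |
| teal | 4.00 | 0 | 57.0 | 14.6 | 0 |
| ochre | 0.625 | 0.2 | 51.8 | 20.2 | 1.9 |
| ochre | 1.25 | 0 | 53.8 | 20.7 | 1.1 |
| ochre | 1.67 | 0 | 54.0 | 20.3 | 0 |
| ochre | 2.50 | 0 | 54.3 | 20.1 | 0.6 |
| ochre | 3.00 | 0 | 54.2 | 20.6 | 0 |
| ochre | 4.00 | 0 | 54.0 | 20.2 | 0 |
| violet | 0.333 | 0.9 | 49.9 | 19.5 | 12.9 |
| violet | 0.833 | 0 | 62.0 | 20.2 | 0.1 |
| violet | 1.67 | 0 | 63.8 | 19.4 | 0.2 |
| violet | 2.50 | 0.8 | 64.0 | 19.8 | 0 |
| violet | 4.00 | 0.4 | 64.2 | 19.3 | 0 |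

(each reading ± 0.5 percentage points)

- what was read earlier has a scatter of 0.5 percentage points, one standard deviation
- in a conversion Q counts as not yet reacted
- the reaction counts as stopped when no species that holds the D and Q together changes by six tenths of a point or more over the second half of the time

* which holds at 6.0 d: what has brought the reaction to rest, or that it has not come to rest (Q counts as not reacted) (all of D has reacted / it is still moving / forward and back rates have come level / no working catalyst is left)
* conversion of D and Q together at 6.0 d
* amount of L at 6.0 d, in percent of the D and Q together charged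
* amount of E at 6.0 d, in percent of the D and Q together charged
* amount of G if the flask were left three thousand times as long, in percent of the D and Q together charged

I called f the lost share: the part of the charged D that stood at the last reading as neither L nor E. It read 32.4% in teal, 31.5% in ochre and 19.8% in violet.

Two versions of the flask could be done in the head. With f held at violet's value, the flask would lose 18.0% of D and Q together. With f growing in proportion to D, it would lose 36.0%. Teal, with the flask's charge of D, had an f above violet's and below that proportion, so I put the flask between these two versions. What did grow with the charge was the lost part over the kept part, the kept part being the selectivity towards L and E. So I took charge × kept / lost from each run: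

teal 0.835 M, ochre 0.871 M, violet 0.810 M

H = 0.839 M

f = charge / (charge + H)

H is the level charge, the charge of D at which lost and kept parts come equal, read at this feed time and this amount of Z.

For the flask this gave f = 32.3%, so I reckoned a loss of 29.4% of the whole. Teal's E stood 0.0106 M above its Q. Adding that to the flask's Q, I put E at 11.5% and L at 59.1%. Teal's last reading had D at 0% and G at 0%, so I expected both gone.

The forecast said all of D has reacted, conversion 100%, L 59%, E 11% and G 0%, adding that “the lower Q is an extrapolation”. My E stood slightly above its E.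

The flask gave all of D has reacted, conversion 100%, L 59.8%, E 11.8% and G 0%.

    D + Z → Z + G (k = 5.42 /M/min)
    Z + Q → Z + E (k = 3220 /M/min)
    Z + G → Z + L (k = 2.23 /M/min)
    D ⇌ Q (K = 0.115, k = 4.87 × 10⁻⁴ /min)
    G → J (k = 3.24 × 10⁻⁵ /min)
    2 D → X (k = 0.0204 /M/min)

The flask left 28.4% outside L and E, against my 29.4%; it stood as X 28.0% and J 0.434%. The neighbour took 1.0 M of D with Q unchanged. H gave it f = 54.4%, so a loss of 52.3% of the whole. It ended with L 47.3% and E 5.98%, leaving 46.8% outside them, less than reckoned. Its own level charge came to 1.06 M, above the 0.839 M I carried.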